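**Strategy**

The route rests on disconnecting the bond between the ketone carbon and C1 of the 3,4,5-trimethoxyphenyl ring. The key step adds 3,4,5-trimethoxyphenylmagnesium bromide to the N-methoxy-N-methylamide of (R)-2-(4-allyl-2,6-dimethoxyphenoxy)propanoic acid, completing the carbon skeleton in one operation. It exploits the ketone carbon next to the O-bearing stereocentre: the Mg-chelated tetrahedral adduct masks the configurationally labile α-aryloxy ketone until acidic quench, and the C–Mg bond fixes the ring position (para to the central methoxy) that Friedel–Crafts acylation of 1,2,3-trimethoxybenzene cannot reach. The stereocentre comes from ethyl (S)-lactate by Mitsunobu inversion with 4-allyl-2,6-dimethoxyphenol.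

Key step: step 3

Remark: the stereocentre of the target is R (priorities O > C=O > CH3 > H).
Assumption: 3,4,5-trimethoxyphenylmagnesium bromide (5) is taken as its commercial 0.5 M THF solution and titrated before use.

**Route**

Step 1
Reactants: 1 4-allyl-2,6-dimethoxyphenol (methoxyeugenol); 2 ethyl (S)-lactate
Product: 3 ethyl (R)-2-(4-allyl-2,6-dimethoxyphenoxy)propanoate
Conditions: PPh3 (1.3 equiv), DIAD (1.3 equiv), THF, 0 °C → rt
Reagents that add atoms: none
Why: Mitsunobu etherification, in which the phenoxide (phenol pKa about 10) displaces the alkoxyphosphonium of the lactate in an SN2 step that inverts the carbinol carbon from S to R and so sets the only stereocentre of the target.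

Step 2
Reactants: 3 ethyl (R)-2-(4-allyl-2,6-dimethoxyphenoxy)propanoate
Product: 4 (R)-2-(4-allyl-2,6-dimethoxyphenoxy)-N-methoxy-N-methylpropanamide
Conditions: MeNH(OMe)·HCl (1.5 equiv), iPrMgCl (3.0 equiv), THF, −20 → −10 °C; aq NH4Cl
Reagents that add atoms: N,O-dimethylhydroxylamine hydrochloride, CNOC.Cl
Why: Weinreb amide formation from an ester by aminolysis with chloromagnesium N-methoxy-N-methylamide made in the flask, which at −20 °C should acylate faster than it enolises the α-aryloxy ester, so the R centre is kept and the allyl group is untouched.

Step 3
Reactants: 4 (R)-2-(4-allyl-2,6-dimethoxyphenoxy)-N-methoxy-N-methylpropanamide; 5 3,4,5-trimethoxyphenylmagnesium bromide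
Product: 7 (R)-2-(4-allyl-2,6-dimethoxyphenoxy)-1-(3,4,5-trimethoxyphenyl)propan-1-one, via bromomagnesium hemiaminal alkoxide 6 (not isolated)
Conditions: 5 (1.5 equiv, 0.5 M in THF), THF, −20 → 0 °C; then 1 M HCl, 0 °C
Reagents that add atoms: none
Why: Weinreb ketone synthesis: the aryl Grignard adds to the amide carbonyl and the resulting bromomagnesium alkoxide 6 is held as a five-membered O–Mg–OMe chelate (supported by the α-aryloxy oxygen) that cannot expel nitrogen, so a second addition is excluded, and the cold acidic quench then collapses the hemiaminal to the ketone and N,O-dimethylhydroxylamine. The closest known reaction type is the addition of aryl Grignard reagents to lactic-acid-derived α-alkoxy N-methoxy-N-methylamides. No ring is closed and no new stereocentre remains in the product (the hemiaminal carbon of 6 is transient); the R centre from step 1 should be retained because carbonyl addition outpaces α-deprotonation and the enolisable α-aryloxy ketone exists only after the quench. The step needs mono-addition, chemoselectivity over the terminal alkene and the aryl methyl ethers, and the 3,4,5-substitution pattern; the chelate secures the first, the non-electrophilic allyl group the second, and the position of the C–Mg bond the third.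

**Compound list**

1 | 4-allyl-2,6-dimethoxyphenol (methoxyeugenol) | C=CCc1cc(OC)c(O)c(OC)c1 | starting material
2 | ethyl (S)-lactate | C[C@H](O)C(=O)OCC | starting material
3 | ethyl (R)-2-(4-allyl-2,6-dimethoxyphenoxy)propanoate | C=CCc1cc(OC)c(O[C@H](C)C(=O)OCC)c(OC)c1 | intermediate
4 | (R)-2-(4-allyl-2,6-dimethoxyphenoxy)-N-methoxy-N-methylpropanamide | C=CCc1cc(OC)c(O[C@H](C)C(=O)N(C)OC)c(OC)c1 | intermediate
5 | 3,4,5-trimethoxyphenylmagnesium bromide | COc1cc([Mg]Br)cc(OC)c1OC | starting material
6 | bromomagnesium hemiaminal alkoxide (tetrahedral adduct of 4 and 5, hemiaminal carbon of undefined configuration) | C=CCc1cc(OC)c(O[C@H](C)C(O[Mg]Br)(N(C)OC)c2cc(OC)c(OC)c(OC)c2)c(OC)c1 | intermediate (not isolated)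
7 | (R)-2-(4-allyl-2,6-dimethoxyphenoxy)-1-(3,4,5-trimethoxyphenyl)propan-1-one | C=CCc1cc(OC)c(O[C@H](C)C(=O)c2cc(OC)c(OC)c(OC)c2)c(OC)c1 | target

**Totals**

Total step count: 3
Longest linear sequence: 3 steps (1 or 2 → 3 → 4 → 7)

**Steps most likely to fail**

Step 3 (key step). The aryl Grignard may act as a base, either removing the α-proton of the amide (erosion of configurational purity) or cleaving the N-methoxy group, and addition of the electron-rich aryl nucleophile may be slow. The fallback forms the same bond under neutral conditions by a Liebeskind–Srogl coupling; it sets out from 3 and returns at 7. Ester 3 should be converted with Me3Al/PhSH (CH2Cl2, 0 °C → rt) into S-phenyl (R)-2-(4-allyl-2,6-dimethoxyphenoxy)propanethioate F1. F1 would then be coupled with commercial 3,4,5-trimethoxyphenylboronic acid (COc1cc(B(O)O)cc(OC)c1OC) using catalytic Pd2(dba)3/tri(2-furyl)phosphine and copper(I) thiophene-2-carboxylate (THF, 50 °C), which should give 7 without any base.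

Step 2. The basic magnesium amide/iPrMgCl medium may partly enolise the α-aryloxy ester, or aminolysis may stall next to the bulky di-ortho-substituted aryloxy group. The fallback reverses the order of events; it sets out from 2 and returns at 4. Ethyl (S)-lactate 2 should first be converted (MeNH(OMe)·HCl, iPrMgCl, THF, −20 °C) into (S)-2-hydroxy-N-methoxy-N-methylpropanamide F2, whose stereocentre is shielded as the magnesium alkoxide. Mitsunobu coupling of F2 with phenol 1 (PPh3, DIAD, THF, 0 °C → rt) should then give 4 directly with inversion.

Step 1. The di-ortho-substituted phenol may couple slowly, letting the activated lactate eliminate to the acrylate or alkylate the hydrazide instead. The fallback replaces redox activation by a sulfonate displacement; it sets out from 2 and returns at 3. Ethyl (S)-lactate 2 should be converted (Tf2O, 2,6-lutidine, CH2Cl2, −78 °C) into ethyl (S)-2-(trifluoromethylsulfonyloxy)propanoate F3. SN2 displacement of F3 by the potassium phenoxide of 1 (K2CO3, MeCN, −20 → 0 °C) should give 3 with clean inversion.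

**Further compounds**

F1 | step 3 | S-phenyl (R)-2-(4-allyl-2,6-dimethoxyphenoxy)propanethioate | C=CCc1cc(OC)c(O[C@H](C)C(=O)Sc2ccccc2)c(OC)c1
F2 | step 2 | (S)-2-hydroxy-N-methoxy-N-methylpropanamide | C[C@H](O)C(=O)N(C)OC
F3 | step 1 | ethyl (S)-2-(trifluoromethylsulfonyloxy)propanoate | C[C@H](OS(=O)(=O)C(F)(F)F)C(=O)OCC
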